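The product in these flasks can be read through what it leaves behind. Each handed substrate is half of the pair, so a product percentage gives a fraction left, as long as no substrate crosses over.

| setting | ash | elm | flask |
|---|---|---|---|
| left-handed substrate | 0.020 M | 0.020 M | 0.020 M |
| right-handed substrate | 0.020 M | 0.020 M | 0.020 M |
| partner | 0.044 M (fed, over 4.0 min) | 0.088 M (fed, over 4.0 min) | 0.0440 M (fed, over 4.0 min) |
| free catalyst | 1 mM | 1 mM | 1.0 mM |
| remark | the very flask that is asked about, followed so far | run made earlier |  |
| time |  |  | 15 min |

ash run (percent of the left-handed substrate and right-handed substrate together charged)

| time / s | left-handed product / % | right-handed product / % |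
|---|---|---|
| 10.0 | 0 | 0.2 |
| 20.0 | 0 | 0.7 |
| 30.0 | 0.4 | 0.8 |
| 50.0 | 1.8 | 0.4 |
| 80.0 | 3.7 | 0.8 |

elm run (percent of the left-handed substrate and right-handed substrate together charged)

| time / min | left-handed product / % | right-handed product / % |
|---|---|---|
| 1.33 | 6.3 | 3.0 |
| 2.50 | 17.5 | 5.6 |
| 4.00 | 28.9 | 11.5 |
| 5.00 | 33.9 | 13.8 |
| 6.00 | 39.1 | 16.7 |

(standard deviation of a reading: 0.5 percentage points)

- left-handed product and right-handed product together, in percent of the left-handed substrate and right-handed substrate charged together, at 15 min
- excess of left-handed product over right-handed product in the product at 15 min
- whether the exchange between left-handed substrate and right-handed substrate keeps pace with the reaction: how far the product's excess at 15 min gets from its value without exchange to its value with instant exchange (above 80 % keeps pace, below 20 % hardly takes part, else lags behind)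

- free catalyst is single-handed; left-handed substrate and right-handed substrate are mirror images of each other, charged as a racemate, each of them at the stated concentration
- steps under discussion: partner + free catalyst + left-handed substrate -> free catalyst + left-handed product; partner + free catalyst + right-handed substrate -> free catalyst + right-handed product; left-handed substrate <-> right-handed substrate; free catalyst -> spent catalyst; partner -> decomposition product; free catalyst <-> dormant form
- an excess is the difference of the two amounts in percent of their sum
- an excess is below zero if the other one leads

Elm's last reading gives 3.75 for the log of the left-handed fraction left over the log of the right-handed fraction left, the apparent selectivity factor. At 4.00 min it stood at 3.30. Without exchange, and with both steps first order in substrate, this factor holds constant. With readings good to 0.5 percentage points the rise is a hint, not a proof, but on it I commit to an exchange that lags behind.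

Now call minus the log of the right-handed fraction left the exposure. Ash, the asked flask followed so far, reads 0.484 of elm's product at 80.0 s, against a ratio of partner charges of 0.500, so I take exposure in proportion to partner.

Elm, end of feed: 0.261; last reading: 0.406; so 0.0726 min⁻¹ on a mean partner of 68.8 mM.

Flask, end of feed: 0.131.

Flask at 15 min, partner held at its charge: exposure 0.641, yield 69.2 %.

The weak link is that held partner, since the charge is 1.10 equivalents of the two substrates together. Reforged, my estimate of partner runs from 35.9 mM to 16.3 mM:

Mean partner 26.1 mM; exposure 0.434; yield 57.8 %; excess 39.1 %.

That excess is reckoned without exchange, so I expect the flask's excess above it.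

The forecast gave a yield of 56 % (46 % to 65 %), an excess of 41 % (34 % to 49 %) and an exchange that hardly takes part, reading “plain kinetic resolution, so the exchange looks slow”.

The flask gives a yield of 53.8 %, an excess of 44.7 %, and an exchange that lags behind, 66 % of the way to the excess with instant exchange.

    partner + free catalyst + left-handed substrate → free catalyst + left-handed product (k = 210 M⁻² s⁻¹)
    partner + free catalyst + right-handed substrate → free catalyst + right-handed product (k = 71.0 M⁻² s⁻¹)
    left-handed substrate ⇌ right-handed substrate (k = 0.00310 s⁻¹)
    free catalyst → spent catalyst (k = 0.00180 s⁻¹)
    partner → decomposition product (k = 7.20 × 10⁻⁶ s⁻¹)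
    free catalyst ⇌ dormant form (K = 1.80, k = 0.00530 s⁻¹)

By its product the flask has a factor of 4.26, higher than the 3.75 read from elm. Counted as if no substrate crossed over, the flask's product leaves 22.2 % of the left-handed substrate, yet 44 % of its charge remains at 15.0 min. The neighbouring flask, the same but with 2.5 × 10⁻⁴ M of free catalyst, reaches a yield of 22.5 % and an excess of 47.9 %. Its factor is 3.25, lower than the flask's, and its count leaves 66.7 % of the left-handed substrate where 76 % of the charge remains.

All runs are simulated on assumed constants.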